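**Assumptions (stated once):** (i) The C6 methyl acetal of ludongnin H is the anomer favoured under acid equilibration (anomeric effect). (ii) All stereochemistry below is traced to the single stereocentre of **1**. Atom labels use kauranoid numbering.

## Retrosynthetic overview
1. Target ← Fischer methyl acetalisation of a C6 lactol, made from the 6,19-γ-lactone by DIBAL; the C15 ketone is restored by oxidation.
2. Spiro ring A (C4/C5/C10) ← Diels–Alder of a C10-exocyclic 1,3-diene with 4-methylbutenolide.
3. The bicyclo[3.2.1]octanone (rings C and D) ← 5-exo radical cyclisation onto the cyclohexene from a Diels–Alder of butadiene with an alkylidene β-ketoester δ-lactone.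
4. That lactone ← intramolecular Knoevenagel condensation of an aldehyde from (R)-1-O-benzylglycerol (C9–C10–C20) acylated with ethyl 3-oxopentanoate (C7, C8, C15–C17).
5. Ring order: δ-lactone → ring C → ring D → ring A → THF acetal.

## Route

**Step 1**
Reactants: 1 (R)-3-(benzyloxy)propane-1,2-diol; 2 ethyl 3-oxopentanoate
Product: 3 (S)-3-(benzyloxy)-2-hydroxypropyl 3-oxopentanoate
Conditions: DMAP (0.1 equiv), PhMe, 110 °C, EtOH distilled off
Reagents that add atoms: none (the acyl group comes from reactant 2)
Why: Transesterification through an acylketene is selective for the primary OH. The one stereocentre of 1 (the future C10 carbinol) is carried forward unchanged.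

**Step 2**
Reactants: 3
Product: 4 (S)-3-(benzyloxy)-2-(TBSO)propyl 3-oxopentanoate
Conditions: TBSCl (1.3 equiv), imidazole, DMF, 0 °C → rt
Reagents that add atoms: tert-butyldimethylsilyl chloride, CC(C)(C)[Si](C)(C)Cl
Why: Silyl protection of the secondary alcohol sets the γ-alkoxy group that will control facial selectivity later.

**Step 3**
Reactants: 4
Product: 5 (S)-2-(TBSO)-3-hydroxypropyl 3-oxopentanoate
Conditions: H2 (1 atm), 10% Pd/C, EtOAc, rt
Reagents that add atoms: none (H2 adds hydrogen only)
Why: Hydrogenolysis removes the benzyl ether and leaves the TBS ether and the β-ketoester intact.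

**Step 4**
Reactants: 5
Product: 6 (R)-2-(TBSO)-3-oxopropyl 3-oxopentanoate
Conditions: Dess–Martin periodinane, NaHCO3, CH2Cl2, 0 °C → rt
Reagents that add atoms: none
Why: Buffered, mild oxidation gives the C9 aldehyde without epimerising the α-silyloxy stereocentre.

**Step 5**
Reactants: 6
Product: 7 (S)-5-(TBSO)-3-propionyl-5,6-dihydro-2H-pyran-2-one
Conditions: piperidine (0.1 equiv), AcOH (0.1 equiv), CH2Cl2 (0.01 M), 4 Å MS, rt
Reagents that add atoms: none (loses H2O)
Why: Intramolecular Knoevenagel condensation closes the δ-lactone (C7–C8=C9–C10–C20–O). The endocyclic alkene forces C7 and C10 cis, which fixes cis ring fusion in the next step.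

**Step 6**
Reactants: 7; 8 buta-1,3-diene
Product: 9 cis-fused bicyclic lactone with C8 propionyl, C10-OTBS and a C12=C13 cyclohexene
Conditions: butadiene (10 equiv), Me2AlCl (1.2 equiv), CH2Cl2, –78 → 0 °C, sealed tube
Reagents that add atoms: none (butadiene is reactant 8)
Why: The chelated alkylidene β-ketoester is a strongly activated dienophile. Diels–Alder cycloaddition forms ring C and the C8 quaternary centre; the diene approaches anti to the γ-OTBS group, so C11 ends up trans to OTBS. Suprafacial addition to the cyclic dienophile puts C15 and H9 cis, on the face opposite C7/C10. Butadiene is symmetric, so there is no regiochemistry issue.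

**Step 7**
Reactants: 9
Product: 10 C16 α-bromoketone (C16 epimer mixture)
Conditions: CuBr2 (2.2 equiv), EtOAc/CHCl3 1:1, reflux
Reagents that add atoms: copper(II) bromide, Br[Cu]Br
Why: α-Bromination of a ketone. C16 is the only enolisable α-carbon because C8 is quaternary, and CuBr2 leaves the isolated alkene untouched.

**Step 8**
Reactants: 10
Product: 11 bicyclo[3.2.1]octan-15-one fused to the δ-lactone, with 10-OTBS and 16-exo-methyl
Conditions: Bu3SnH (1.5 equiv, syringe pump), AIBN (0.2 equiv), PhH (0.01 M), 80 °C; then DBU, CH2Cl2, rt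
Reagents that add atoms: none (tributyltin hydride adds hydrogen only)
Why: The α-keto radical at C16 undergoes 5-exo radical cyclisation onto C13. C15 is axial on C8, so C16 bonds to C13 on the same face. This closes ring D and fixes C13 (H up) by ring geometry. DBU epimerises C16, the only α-H, to the thermodynamically favoured exo-methyl isomer.

**Step 9**
Reactants: 11
Product: 12 10-hydroxy lactone
Conditions: HF·pyridine, THF/pyridine, 0 °C → rt
Reagents that add atoms: none
Why: Acidic fluoride removes the TBS group; basic fluoride is avoided to limit translactonisation.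

**Step 10**
Reactants: 12
Product: 13 10-oxo lactone (α-alkoxy ketone)
Conditions: Dess–Martin periodinane, NaHCO3, CH2Cl2, rt
Reagents that add atoms: none
Why: Oxidation removes the temporary C10 stereocentre, which has already set C8, C9 and C13.

**Step 11**
Reactants: 13; 14 allyltriphenylphosphonium bromide
Product: 15 C10-exocyclic 1,3-diene
Conditions: 14, KOtBu, THF, –78 → 0 °C
Reagents that add atoms: none (14 is a reactant)
Why: Wittig olefination with a non-stabilised ylide converts the less hindered C10 ketone. The neopentylic C15 ketone does not react. The vinyl group ends up mainly syn to the small C20 methylene.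

**Step 12**
Reactants: 15; 16 4-methylfuran-2(5H)-one
Product: 17 spiro adduct with the 6,19-γ-lactone and a C1=C2 alkene
Conditions: 16 (5 equiv), BHT, PhMe, 180 °C, sealed tube
Reagents that add atoms: none (16 is a reactant)
Why: Diels–Alder cycloaddition builds ring A and sets C4, C5 and C10 together.
- Regiochemistry is "ortho" (C10–C5 and C3–C4 bonds).
- The butenolide is cis-fused, so C18 and H5 are cis, and C19 and C6 are cis.
- Exo approach, disfavoured for endo by the bulky C9 substituent, places the lactone cis to C20.
- The dienophile approaches the face syn to H9, away from the C11/C14 methylenes of ring C, which fixes C10.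

**Step 13**
Reactants: 17
Product: 18 6,19-lactone with saturated ring A
Conditions: H2 (1 atm), 10% Pd/C, EtOAc, rt
Reagents that add atoms: none
Why: Hydrogenation of the disubstituted C1=C2 alkene creates no stereocentre.

**Step 14**
Reactants: 18
Product: 19 C6 lactol with C15 alcohol (anomer and C15 epimer mixtures)
Conditions: DIBAL-H (4 equiv), CH2Cl2, –78 °C; Rochelle salt work-up
Reagents that add atoms: none (DIBAL-H adds hydrogen only)
Why: Partial lactone reduction gives the lactol from the more strained, more electrophilic γ-lactone. The hindered neopentylic δ-lactone at C7 survives. The C15 ketone is also reduced here; its stereocentre is erased again in step 16.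

**Step 15**
Reactants: 19
Product: 20 C6 methyl acetal with C15 alcohol
Conditions: MeOH, CSA (0.1 equiv), rt
Reagents that add atoms: methanol, CO
Why: Fischer glycosidation of the lactol forms the cis-fused THF acetal, and C6 equilibrates to the anomer favoured by the anomeric effect.

**Step 16**
Reactants: 20
Product: 21 ludongnin H
Conditions: Dess–Martin periodinane, NaHCO3, CH2Cl2, rt
Reagents that add atoms: none
Why: Oxidation of the C15 alcohol restores the ketone, and the acetal is inert to these conditions.

## Compound list
1 | (R)-3-(benzyloxy)propane-1,2-diol | OC[C@@H](O)COCc1ccccc1 | starting material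
2 | ethyl 3-oxopentanoate | CCOC(=O)CC(=O)CC | starting material
3 | (S)-3-(benzyloxy)-2-hydroxypropyl 3-oxopentanoate | CCC(=O)CC(=O)OC[C@@H](O)COCc1ccccc1 | intermediate
4 | (S)-3-(benzyloxy)-2-(TBSO)propyl 3-oxopentanoate | CCC(=O)CC(=O)OC[C@@H](O[Si](C)(C)C(C)(C)C)COCc1ccccc1 | intermediate
5 | (S)-2-(TBSO)-3-hydroxypropyl 3-oxopentanoate | CCC(=O)CC(=O)OC[C@@H](O[Si](C)(C)C(C)(C)C)CO | intermediate
6 | (R)-2-(TBSO)-3-oxopropyl 3-oxopentanoate | CCC(=O)CC(=O)OC[C@@H](O[Si](C)(C)C(C)(C)C)C=O | intermediate
7 | (S)-5-(TBSO)-3-propionyl-5,6-dihydro-2H-pyran-2-one | CCC(=O)C1=C[C@H](O[Si](C)(C)C(C)(C)C)COC1=O | intermediate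
8 | 1,3-butadiene | C=CC=C | starting material
9 | cis-fused Diels–Alder lactone (C8 propionyl, 10-OTBS, Δ12,13) | CCC(=O)[C@]12CC=CC[C@H]1[C@H](O[Si](C)(C)C(C)(C)C)COC2=O | intermediate
10 | C16 α-bromoketone of 9 (C16 epimer mixture) | CC(Br)C(=O)[C@]12CC=CC[C@H]1[C@H](O[Si](C)(C)C(C)(C)C)COC2=O | intermediate
11 | bicyclo[3.2.1]octanone lactone, 10-OTBS, 16-exo-methyl | O=C1OC[C@@H](O[Si](C)(C)C(C)(C)C)[C@@H]2CC[C@@H]3C[C@]12C(=O)[C@H]3C | intermediate
12 | 10-hydroxy lactone | O=C1OC[C@@H](O)[C@@H]2CC[C@@H]3C[C@]12C(=O)[C@H]3C | intermediate
13 | 10-oxo lactone | O=C1OCC(=O)[C@@H]2CC[C@@H]3C[C@]12C(=O)[C@H]3C | intermediate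
14 | allyltriphenylphosphonium bromide | C=CC[P+](c1ccccc1)(c1ccccc1)c1ccccc1.[Br-] | starting material
15 | C10-exocyclic 1,3-diene lactone (E/Z unspecified) | O=C1OCC(=CC=C)[C@@H]2CC[C@@H]3C[C@]12C(=O)[C@H]3C | intermediate
16 | 4-methylfuran-2(5H)-one | CC1=CC(=O)OC1 | starting material
17 | spiro Diels–Alder adduct (6,19-lactone, Δ1,2) | O=C1OC[C@]2(C)CC=C[C@]3(COC(=O)[C@@]45C[C@@H](CC[C@H]43)[C@H](C)C5=O)[C@H]12 | intermediate
18 | saturated 6,19-lactone | O=C1OC[C@]2(C)CCC[C@]3(COC(=O)[C@@]45C[C@@H](CC[C@H]43)[C@H](C)C5=O)[C@H]12 | intermediate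
19 | C6 lactol, C15 alcohol (anomer and C15 epimer mixtures) | OC1OC[C@]2(C)CCC[C@]3(COC(=O)[C@@]45C[C@@H](CC[C@H]43)[C@H](C)C5O)[C@H]12 | intermediate
20 | C6 methyl acetal, C15 alcohol (C15 epimer mixture) | CO[C@H]1OC[C@]2(C)CCC[C@]3(COC(=O)[C@@]45C[C@@H](CC[C@H]43)[C@H](C)C5O)[C@H]12 | intermediate
21 | ludongnin H | CO[C@H]1OC[C@]2(C)CCC[C@]3(COC(=O)[C@@]45C[C@@H](CC[C@H]43)[C@H](C)C5=O)[C@H]12 | target

**Total steps: 16. Longest linear sequence: 16 (from 1).**

## Three steps most likely to fail
1. **Step 12 (spiro Diels–Alder).** It joins two congested termini and depends on diene geometry, exo/endo preference and facial selectivity. Fallback: use citraconic anhydride as the dienophile, which is more reactive, then apply regioselective NaBH4 reduction at the more hindered carbonyl to reach the same 6,19-lactone.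
2. **Step 14 (lactone to lactol in the presence of a second lactone and a ketone).** Fallback: reduce everything to the polyol with LiAlH4, then re-form the C7/C20 lactone and the C6 lactol by TEMPO/PhI(OAc)2 oxidative lactonisation, and finish with Dess–Martin oxidation at C15.
3. **Step 8 (5-exo radical cyclisation of an electrophilic α-keto radical onto an unactivated alkene).** Fallback: replace it with a Pd(II) cycloalkenylation of the C15 silyl enol ether onto the cyclohexene, followed by hydrogenation, which closes the C13–C16 bond by a polar, metal-mediated route.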